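The target is the primary monoester of a syn-2-alkyl-1-aryl-propane-1,3-diol. The key step exploits that the ester O–CH2 carbon is a formaldehyde-level (acetal-type) carbon and that its neighbour, the CH carbon C2, lies α to the carbinol carbon C3 that carries a 3,4-dimethoxyphenyl ring: at the aryl ketone level C2 is an enolate carbon. The lithium azaenolate of the RAMP hydrazone of 1,5-bis(3,4-dimethoxyphenyl)pent-4-en-1-one is therefore alkylated with the iodomethyl ester of O-silylated (Z)-2-(hydroxymethyl)but-2-enoic acid, which joins both halves, delivers the whole acyloxymethyl arm and sets C2 in one operation. Hydrazone hydrolysis, catalyst-controlled ketone reduction (C3) and desilylation follow.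

Key step: step 10

Remark: the target is read as the (Z)-enoate (CH3 cis to C=O) of the (2R,3S)-alcohol (cinnamyl group and OH syn along OCH2–C2–C3–Ar); crotonaldehyde is used as the commercial (E)-isomer, and (E)-3,4-dimethoxycinnamyl alcohol and RAMP are taken as commercial.

Step 1
Reactants: 1 (E)-but-2-enal (crotonaldehyde)
Product: 3 (Z)-2-bromobut-2-enal, via 2,3-dibromobutanal 2 (not isolated)
Conditions: Br2, CH2Cl2, 0 °C; then Et3N, 0 °C → rt
Reagents that add atoms: bromine BrBr
Why: Bromination–dehydrobromination (anti addition of Br2, then E1cB loss of HBr with Et3N) should give the α-bromo enal as the thermodynamically preferred (Z)-isomer, with methyl trans to the formyl group as in the starting (E)-enal.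

Step 2
Reactants: 3 (Z)-2-bromobut-2-enal
Product: 4 (Z)-2-bromobut-2-en-1-ol
Conditions: NaBH4, CeCl3·7H2O, MeOH, 0 °C
Reagents that add atoms: none
Why: Luche reduction should reduce the aldehyde in a 1,2-sense without touching the vinyl bromide or the alkene geometry.

Step 3
Reactants: 4 (Z)-2-bromobut-2-en-1-ol
Product: 5 tert-butyl{[(Z)-2-bromobut-2-en-1-yl]oxy}diphenylsilane
Conditions: TBDPSCl, imidazole, CH2Cl2, 0 °C → rt
Reagents that add atoms: tert-butylchlorodiphenylsilane CC(C)(C)[Si](Cl)(c1ccccc1)c1ccccc1
Why: Standard silylation of a primary alcohol gives a TBDPS ether that should survive organolithium, aqueous acid and amide base and later shields the ester carbonyl.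

Step 4
Reactants: 5 tert-butyl{[(Z)-2-bromobut-2-en-1-yl]oxy}diphenylsilane
Product: 8 (Z)-2-{[(tert-butyldiphenylsilyl)oxy]methyl}but-2-enoic acid, via vinyllithium 6 (not isolated), via lithium carboxylate 7 (not isolated)
Conditions: t-BuLi (2.1 equiv), Et2O, −78 °C; CO2 (g), −78 → 0 °C; cold 1 M HCl
Reagents that add atoms: carbon dioxide O=C=O
Why: Halogen–lithium exchange and carboxylation of the configurationally stable vinyllithium both proceed with retention at −78 °C, which fixes the methyl group cis to the carboxyl group.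

Step 5
Reactants: 8 (Z)-2-{[(tert-butyldiphenylsilyl)oxy]methyl}but-2-enoic acid
Product: 9 chloromethyl (Z)-2-{[(tert-butyldiphenylsilyl)oxy]methyl}but-2-enoate
Conditions: ClCH2OSO2Cl, NaHCO3, Bu4NHSO4 (cat.), CH2Cl2/H2O, rt
Reagents that add atoms: chloromethyl chlorosulfate ClCOS(=O)(=O)Cl
Why: Phase-transfer O-alkylation of the carboxylate with chloromethyl chlorosulfate (chlorosulfate as leaving group) is a standard chloromethyl ester synthesis that leaves the silyl ether and the enoate geometry untouched.

Step 6
Reactants: 9 chloromethyl (Z)-2-{[(tert-butyldiphenylsilyl)oxy]methyl}but-2-enoate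
Product: 10 iodomethyl (Z)-2-{[(tert-butyldiphenylsilyl)oxy]methyl}but-2-enoate
Conditions: NaI, acetone, rt, dark
Reagents that add atoms: sodium iodide [Na+].[I-]
Why: Finkelstein exchange, driven by precipitation of NaCl, should give the much more reactive iodomethyl ester, which is used at once.

Step 7
Reactants: 11 (E)-3-(3,4-dimethoxyphenyl)prop-2-en-1-ol
Product: 12 4-[(E)-3-bromoprop-1-en-1-yl]-1,2-dimethoxybenzene
Conditions: PBr3, Et2O, 0 °C
Reagents that add atoms: phosphorus tribromide BrP(Br)Br
Why: Nucleophilic substitution of the allylic alcohol via its bromophosphite should give the conjugated (E)-cinnamyl bromide, which is used crude and cold because it ionises easily.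

Step 8
Reactants: 13 1-(3,4-dimethoxyphenyl)ethan-1-one; 14 RAMP [(R)-1-amino-2-(methoxymethyl)pyrrolidine]
Product: 15 (E)-RAMP hydrazone of 1-(3,4-dimethoxyphenyl)ethan-1-one (amino nitrogen syn to methyl)
Conditions: p-TsOH (cat.), cyclohexane, reflux, Dean–Stark
Reagents that add atoms: none
Why: Acid-catalysed hydrazone formation with azeotropic removal of water should give the hydrazone with the amino nitrogen anti to the aryl ring.

Step 9
Reactants: 15 (E)-RAMP hydrazone of 1-(3,4-dimethoxyphenyl)ethan-1-one; 12 4-[(E)-3-bromoprop-1-en-1-yl]-1,2-dimethoxybenzene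
Product: 17 RAMP hydrazone of (E)-1,5-bis(3,4-dimethoxyphenyl)pent-4-en-1-one, via lithium azaenolate 16 (not isolated)
Conditions: LDA, THF, 0 °C; then 12, −78 °C → rt
Reagents that add atoms: none
Why: Enders-type hydrazone alkylation, in which LDA deprotonates the methyl group syn to nitrogen and the azaenolate displaces the primary allylic bromide in an SN2 sense, should keep the (E)-styrene and forms no stereocentre yet.

Step 10
Reactants: 17 RAMP hydrazone of (E)-1,5-bis(3,4-dimethoxyphenyl)pent-4-en-1-one; 10 iodomethyl (Z)-2-{[(tert-butyldiphenylsilyl)oxy]methyl}but-2-enoate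
Product: 19 RAMP hydrazone of (2R)-3-(3,4-dimethoxyphenyl)-2-[(E)-3-(3,4-dimethoxyphenyl)prop-2-en-1-yl]-3-oxopropyl (Z)-2-{[(tert-butyldiphenylsilyl)oxy]methyl}but-2-enoate, via lithium azaenolate 18 (not isolated)
Conditions: LDA (1.05 equiv), THF, 0 °C; then 10, −100 → −78 °C; pH 7 buffer, −78 °C
Reagents that add atoms: none
Why: LDA removes one C2 proton syn to the hydrazone nitrogen to give the lithium azaenolate 18, expected in the E(C=C)/Z(C–N) geometry with lithium chelated by the methoxymethyl arm, and this carbon displaces iodide from the acetal-type CH2 of 10 in an SN2 step, forming the bond between the ester O–CH2 carbon and C2. The closest known reaction type is the Enders SAMP/RAMP hydrazone α-alkylation, established for alkyl halides and halomethyl ethers; halomethyl carboxylates are known C-alkylating agents for enolates. No ring is closed. The new stereocentre at C2 is set by the RAMP auxiliary: the chelated pyrrolidine blocks one azaenolate face, and by the established sense of induction the (R)-auxiliary, with the cinnamyl arm already in place, should give the arrangement that is 2R in the ketone and the target (formally S in the hydrazone because the CIP ranks change). The step needs chemoselectivity for the CH2–I carbon over the ester carbonyl and the enoate β-carbon, which the high SN2 reactivity of the α-acyloxy iodide at −100 °C, the conjugated α-branched carbonyl and the bulky TBDPSOCH2 group beside it should secure. Quenching at −78 °C should keep the product from E1cB loss of the carboxylate.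

Step 11
Reactants: 19 RAMP hydrazone of the (2R)-acyloxymethyl ketone
Product: 20 (2R)-3-(3,4-dimethoxyphenyl)-2-[(E)-3-(3,4-dimethoxyphenyl)prop-2-en-1-yl]-3-oxopropyl (Z)-2-{[(tert-butyldiphenylsilyl)oxy]methyl}but-2-enoate
Conditions: sat. aq. oxalic acid, Et2O, rt
Reagents that add atoms: water O
Why: Two-phase acid-catalysed hydrazone hydrolysis with oxalic acid should release the ketone under conditions too mild to enolise the α-stereocentre or eliminate the β-acyloxy group, and the auxiliary is recovered from the aqueous phase.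

Step 12
Reactants: 20 (2R)-acyloxymethyl aryl ketone
Product: 22 (2R,3S)-3-(3,4-dimethoxyphenyl)-2-[(E)-3-(3,4-dimethoxyphenyl)prop-2-en-1-yl]-3-hydroxypropyl (Z)-2-{[(tert-butyldiphenylsilyl)oxy]methyl}but-2-enoate, via catechol borate ester 21 (not isolated)
Conditions: (R)-Me-CBS (cat.), catecholborane, toluene, −78 → −40 °C; then MeOH, aq. NaHCO3
Reagents that add atoms: none
Why: In this Corey–Bakshi–Shibata reduction the (R)-oxazaborolidine should bind the ketone with the 3,4-dimethoxyphenyl ring as the large group and deliver hydride to the face that gives the (S)-carbinol (catalyst control), while cold catecholborane spares the alkenes and the ester.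

Step 13
Reactants: 22 (2R,3S)-silyl-protected hydroxy ester
Product: 23 (2R,3S)-3-(3,4-dimethoxyphenyl)-2-[(E)-3-(3,4-dimethoxyphenyl)prop-2-en-1-yl]-3-hydroxypropyl (Z)-2-(hydroxymethyl)but-2-enoate (target)
Conditions: TBAF, AcOH, THF, 0 °C → rt
Reagents that add atoms: none
Why: Fluoride-mediated desilylation, buffered with acetic acid to suppress acyl migration and to protect the ionisable electron-rich benzylic alcohol, should give the target.

Compound list
1 | (E)-but-2-enal (crotonaldehyde) | C/C=C/C=O | starting material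
2 | 2,3-dibromobutanal | CC(Br)C(Br)C=O | intermediate
3 | (Z)-2-bromobut-2-enal | C/C=C(\Br)C=O | intermediate
4 | (Z)-2-bromobut-2-en-1-ol | C/C=C(\Br)CO | intermediate
5 | tert-butyl{[(Z)-2-bromobut-2-en-1-yl]oxy}diphenylsilane | C/C=C(\Br)CO[Si](c1ccccc1)(c1ccccc1)C(C)(C)C | intermediate
6 | {(E)-1-[(tert-butyldiphenylsilyl)oxy]but-2-en-2-yl}lithium (methyl cis to lithium) | C/C=C(\[Li])CO[Si](c1ccccc1)(c1ccccc1)C(C)(C)C | intermediate
7 | lithium (Z)-2-{[(tert-butyldiphenylsilyl)oxy]methyl}but-2-enoate | C/C=C(/CO[Si](c1ccccc1)(c1ccccc1)C(C)(C)C)C(=O)[O-].[Li+] | intermediate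
8 | (Z)-2-{[(tert-butyldiphenylsilyl)oxy]methyl}but-2-enoic acid | C/C=C(/CO[Si](c1ccccc1)(c1ccccc1)C(C)(C)C)C(=O)O | intermediate
9 | chloromethyl (Z)-2-{[(tert-butyldiphenylsilyl)oxy]methyl}but-2-enoate | C/C=C(/CO[Si](c1ccccc1)(c1ccccc1)C(C)(C)C)C(=O)OCCl | intermediate
10 | iodomethyl (Z)-2-{[(tert-butyldiphenylsilyl)oxy]methyl}but-2-enoate | C/C=C(/CO[Si](c1ccccc1)(c1ccccc1)C(C)(C)C)C(=O)OCI | intermediate
11 | (E)-3-(3,4-dimethoxyphenyl)prop-2-en-1-ol | OC/C=C/c1ccc(OC)c(OC)c1 | starting material
12 | 4-[(E)-3-bromoprop-1-en-1-yl]-1,2-dimethoxybenzene | BrC/C=C/c1ccc(OC)c(OC)c1 | intermediate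
13 | 1-(3,4-dimethoxyphenyl)ethan-1-one | CC(=O)c1ccc(OC)c(OC)c1 | starting material
14 | RAMP, (R)-1-amino-2-(methoxymethyl)pyrrolidine | COC[C@H]1CCCN1N | starting material
15 | (E)-RAMP hydrazone of 1-(3,4-dimethoxyphenyl)ethan-1-one | COC[C@H]1CCCN1/N=C(\C)c1ccc(OC)c(OC)c1 | intermediate
16 | lithium azaenolate of 15 | COC[C@H]1CCCN1N([Li])C(=C)c1ccc(OC)c(OC)c1 | intermediate
17 | RAMP hydrazone of (E)-1,5-bis(3,4-dimethoxyphenyl)pent-4-en-1-one (amino nitrogen syn to CH2) | COC[C@H]1CCCN1/N=C(\CC/C=C/c1ccc(OC)c(OC)c1)c1ccc(OC)c(OC)c1 | intermediate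
18 | lithium azaenolate of 17, E(C=C) | COC[C@H]1CCCN1N([Li])/C(=C/C/C=C/c1ccc(OC)c(OC)c1)c1ccc(OC)c(OC)c1 | intermediate
19 | RAMP hydrazone of ketone 20 (α-carbon formally S) | C/C=C(/CO[Si](c1ccccc1)(c1ccccc1)C(C)(C)C)C(=O)OC[C@@H](C/C=C/c1ccc(OC)c(OC)c1)/C(=N\N1CCC[C@@H]1COC)c1ccc(OC)c(OC)c1 | intermediate
20 | (2R)-3-(3,4-dimethoxyphenyl)-2-[(E)-3-(3,4-dimethoxyphenyl)prop-2-en-1-yl]-3-oxopropyl (Z)-2-{[(tert-butyldiphenylsilyl)oxy]methyl}but-2-enoate | C/C=C(/CO[Si](c1ccccc1)(c1ccccc1)C(C)(C)C)C(=O)OC[C@@H](C/C=C/c1ccc(OC)c(OC)c1)C(=O)c1ccc(OC)c(OC)c1 | intermediate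
21 | catechol borate ester of 22 (1,3,2-benzodioxaborol-2-yl ether at the benzylic oxygen) | C/C=C(/CO[Si](c1ccccc1)(c1ccccc1)C(C)(C)C)C(=O)OC[C@@H](C/C=C/c1ccc(OC)c(OC)c1)[C@H](OB1Oc2ccccc2O1)c1ccc(OC)c(OC)c1 | intermediate
22 | (2R,3S)-3-(3,4-dimethoxyphenyl)-2-[(E)-3-(3,4-dimethoxyphenyl)prop-2-en-1-yl]-3-hydroxypropyl (Z)-2-{[(tert-butyldiphenylsilyl)oxy]methyl}but-2-enoate | C/C=C(/CO[Si](c1ccccc1)(c1ccccc1)C(C)(C)C)C(=O)OC[C@@H](C/C=C/c1ccc(OC)c(OC)c1)[C@H](O)c1ccc(OC)c(OC)c1 | intermediate
23 | (2R,3S)-3-(3,4-dimethoxyphenyl)-2-[(E)-3-(3,4-dimethoxyphenyl)prop-2-en-1-yl]-3-hydroxypropyl (Z)-2-(hydroxymethyl)but-2-enoate | C/C=C(/CO)C(=O)OC[C@@H](C/C=C/c1ccc(OC)c(OC)c1)[C@H](O)c1ccc(OC)c(OC)c1 | target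

Total step count: 13. Longest linear sequence: 10 steps (steps 1–6, then 10–13).

Steps most likely to fail

Step 10. The azaenolate may transfer the acyl group by attack at the ester carbonyl of 10 instead of displacing iodide. The product may lose the carboxylate by β-elimination under residual base. Facial selectivity may be poor if the aryl ketone azaenolate does not adopt one geometry. Fallback: setting out from 17, the azaenolate 18 is generated as before and treated at −78 °C with monomeric formaldehyde (from cracked paraformaldehyde). This aldol-type hydroxymethylation under the same auxiliary control should give the RAMP hydrazone of (R)-2-(hydroxymethyl)-1,5-bis(3,4-dimethoxyphenyl)pent-4-en-1-one F1. Steglich esterification of F1 with acid 8 (EDC, DMAP cat., CH2Cl2, 0 °C) then comes back to the route at 19.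

Step 11. Hydrolysis of the conjugated aryl ketone hydrazone may be slow, and during it C2 may epimerise through enolisation or ene-hydrazine formation, or the β-acyloxy group may be eliminated. Fallback: setting out from 19, the pyrrolidine nitrogen is quaternised with MeI (neat, 60 °C) to the N-methylhydrazonium iodide of 19 F2. This activated C=N bond should hydrolyse quickly in a cold two-phase system (1 M HCl, pentane/Et2O, 0 °C), and the route is rejoined at 20.

Step 12. Facial selectivity may be poor if the catalyst cannot tell the aryl ring from the branched α-carbon or is opposed by the resident C2 stereocentre, and the electron-rich ketone may be reduced only slowly. Fallback: setting out from 20, the control element is changed to outer-sphere Noyori–Ikariya transfer hydrogenation, RuCl(p-cymene)[(S,S)-TsDPEN] in HCO2H/Et3N (5:2) at rt. Its face selection rests on the aryl CH/π contact with the catalyst, not on steric ranking, and it should give the (S)-carbinol 22 directly; no new compound arises (F0).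

Further compounds
F1 | step 10 | RAMP hydrazone of (R)-2-(hydroxymethyl)-1,5-bis(3,4-dimethoxyphenyl)pent-4-en-1-one | OC[C@@H](C/C=C/c1ccc(OC)c(OC)c1)/C(=N\N1CCC[C@@H]1COC)c1ccc(OC)c(OC)c1
F2 | step 11 | N-methylhydrazonium iodide of 19 (methyl on the pyrrolidine nitrogen) | C/C=C(/CO[Si](c1ccccc1)(c1ccccc1)C(C)(C)C)C(=O)OC[C@@H](C/C=C/c1ccc(OC)c(OC)c1)/C(=N\[N+]1(C)CCC[C@@H]1COC)c1ccc(OC)c(OC)c1.[I-]
F0 | step 12 | none | none
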